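The cyclopentenone ring (prostanoid atoms C8–C12) is read as a methyl ketone plus an acryloyl unit. Carbinol carbon C12 and α-carbon C8 are the carbonyl and methyl carbons of 4,4-dimethoxybutan-2-one, and C9–C10–C11 come from an enantiopure β-sulfinylacryloylsilane. In one operation enolate carbon C8 adds to acyl carbon C9, silicon migrates to O9 (Brook), and the sulfinyl-stabilised C11 carbanion closes onto the C12 ketone. This gives the ring and the tertiary carbinol stereocentre from two simple acyclic precursors. Bromination at C10 then expels the sulfoxide. A Wittig reaction and an anti-aldol attach both Z-alkenyl chains and set C8 and C7.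

Key step: step 5

Remark: prostanoid numbering is used (C1 ester carbon, C5=C6, C7 acetoxy carbon, ring C8–C12 with C9 carbonyl, C10 bromine-bearing and C12 carbinol, chain C13–C20). For the sulfoxide induction in step 5, whichever sulfinate antipode delivers the drawn configuration at C11 and C12 is taken, and both are equally available.

Step 1
Reactants: 1 tert-butyldimethyl(prop-2-yn-1-yloxy)silane
Product: 3 1-(tert-butyldimethylsilyl)prop-2-yn-1-ol (racemic), via dilithio alkoxide 2 (not isolated)
Conditions: n-BuLi (1.0 equiv) then s-BuLi (1.2 equiv), THF, −78 to −40 °C; AcOH, −78 °C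
Reagents that add atoms: none
Why: Retro-[1,2]-Brook rearrangement: once the acetylide is in place the second base removes a propargylic proton next to oxygen and silicon moves from O to C because the alkoxide is the more stable anion, and the racemic carbinol centre formed here is erased in step 4.

Step 2
Reactants: 3 1-(tert-butyldimethylsilyl)prop-2-yn-1-ol; 4 menthyl 4-methylbenzenesulfinate (antipode giving (1R,2R)-13 in step 5)
Product: 6 1-(tert-butyldimethylsilyl)-3-(4-methylphenylsulfinyl)prop-2-yn-1-ol (both carbinol epimers), via bis(bromomagnesium) derivative 5 (not isolated)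
Conditions: EtMgBr (2.1 equiv), THF, 0 °C; 4, toluene, −20 to 0 °C; H2O
Reagents that add atoms: none
Why: Andersen sulfoxide synthesis: the alkynyl Grignard carbon displaces mentholate at sulfur with inversion, so the sulfur stereocentre is taken from the enantiopure sulfinate.

Step 3
Reactants: 6 1-(tert-butyldimethylsilyl)-3-(4-methylphenylsulfinyl)prop-2-yn-1-ol
Product: 7 (E)-1-(tert-butyldimethylsilyl)-3-(4-methylphenylsulfinyl)prop-2-en-1-ol (both carbinol epimers)
Conditions: i-Bu2AlH (2.2 equiv), THF, −78 °C; aq. potassium sodium tartrate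
Reagents that add atoms: none
Why: trans-Hydroalumination of the alkynyl sulfoxide, helped by the propargylic aluminium alkoxide, followed by protonolysis gives the E-alkenyl sulfoxide, a known stereoselective reduction that leaves the sulfur configuration untouched.

Step 4
Reactants: 7 (E)-1-(tert-butyldimethylsilyl)-3-(4-methylphenylsulfinyl)prop-2-en-1-ol
Product: 8 (E)-1-(tert-butyldimethylsilyl)-3-(4-methylphenylsulfinyl)prop-2-en-1-one
Conditions: Dess–Martin periodinane, CH2Cl2, 0 to 20 °C
Reagents that add atoms: none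
Why: Dess–Martin oxidation of an α-silyl allylic alcohol to the acylsilane runs without base, so no Brook shift intervenes, the sulfoxide is inert, and both carbinol epimers converge on one compound.

Step 5
Reactants: 9 4,4-dimethoxybutan-2-one; 8 (E)-1-(tert-butyldimethylsilyl)-3-(4-methylphenylsulfinyl)prop-2-en-1-one
Product: 13 (1R,2R)-4-(tert-butyldimethylsilyloxy)-1-(2,2-dimethoxyethyl)-2-(4-methylphenylsulfinyl)cyclopent-3-en-1-ol, via lithium enolate 10 (not isolated), via silyl alkoxide adduct 11 (not isolated), via siloxyallyl lithium 12 (not isolated)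
Conditions: 9, LiN(i-Pr)2 (1.05 equiv), THF, −78 °C; 8, −78 to −30 °C; AcOH, −78 °C; cold aqueous work-up, crude product used at once
Reagents that add atoms: none
Why: Proposed new method: the kinetic lithium enolate 10 adds through C8 to the acylsilane carbonyl C9 (adduct 11), silicon shifts from C9 to O9 ([1,2]-Brook rearrangement), and the siloxyallyl anion 12, stabilised at C11 by the sulfinyl group, attacks the C12 ketone, so that the C8–C9 and C11–C12 bonds form in one flask. The closest known reaction type is the Brook-rearrangement-mediated [3+2] annulation of β-(phenylthio)- or β-silyl-substituted acryloylsilanes with lithium enolates of alkyl methyl ketones; new here is the enantiopure sulfinyl group as the anion-stabilising β-substituent. The single ring, the cyclopentene C8–C12, closes in the 5-exo-trig mode at the ketone carbonyl. C11 is controlled by the sulfur stereocentre (lithium bridges the sulfinyl and ketone oxygens, p-tolyl points away from the forming bond, the sulfur lone pair takes the crowded sector between C10 and C12), and C12 follows from C11 because this chelate demands a cis sulfinyl/oxido pair. The step needs methyl-side enolisation of 9, secured by LiN(i-Pr)2 under kinetic control, and 1,2- rather than 1,4-addition to 8, secured by the hard lithium enolate at −78 °C, the high electrophilicity of the acylsilane carbonyl and the irreversible Brook shift.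

Step 6
Reactants: 13 (1R,2R)-4-(tert-butyldimethylsilyloxy)-1-(2,2-dimethoxyethyl)-2-(4-methylphenylsulfinyl)cyclopent-3-en-1-ol
Product: 15 (S)-2-bromo-4-(2,2-dimethoxyethyl)-4-hydroxycyclopent-2-en-1-one, via bromo sulfinyl ketone 14 (not isolated)
Conditions: N-bromosuccinimide (1.05 equiv), THF, −78 to 20 °C; H2O
Reagents that add atoms: N-bromosuccinimide, O=C1CCC(=O)N1Br
Why: α-Bromination of a silyl enol ether places bromine on C10 anti to the sulfinyl group, and the resulting β-sulfinyl ketone, whose acidic C10–H is syn to sulfur, loses sulfenic acid by sulfoxide syn elimination to give the 2-bromoenone, which erases C11 and leaves C12 untouched.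

Step 7
Reactants: 15 (S)-2-bromo-4-(2,2-dimethoxyethyl)-4-hydroxycyclopent-2-en-1-one
Product: 16 (S)-2-[3-bromo-4-oxo-1-(triethylsilyloxy)cyclopent-2-en-1-yl]acetaldehyde
Conditions: Et3SiOTf (3 equiv), 2,6-lutidine (4.5 equiv), CH2Cl2, 0 °C; then H2O
Reagents that add atoms: triethylsilyl trifluoromethanesulfonate, CC[Si](CC)(CC)OS(=O)(=O)C(F)(F)F; water, O
Why: The silyl triflate with a hindered pyridine silylates the tertiary alcohol and turns the aldehyde acetal into a lutidinium salt that water hydrolyses to the aldehyde, a known near-neutral acetal cleavage that spares the bromoenone and cannot trigger retro-aldol opening at C12.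

Step 8
Reactants: 16 (S)-2-[3-bromo-4-oxo-1-(triethylsilyloxy)cyclopent-2-en-1-yl]acetaldehyde; 17 hexyltriphenylphosphonium bromide
Product: 19 (S)-2-bromo-4-[(Z)-oct-2-en-1-yl]-4-(triethylsilyloxy)cyclopent-2-en-1-one, via hexylidene ylide 18 (not isolated)
Conditions: 17, NaN(SiMe3)2 (1.0 equiv), THF, 0 °C; ylide added slowly to 16, THF, −78 °C
Reagents that add atoms: none
Why: Wittig reaction of a non-stabilised ylide under lithium-free conditions gives the Z-alkene C14=C15 by kinetic cis-oxaphosphetane formation, and slow addition of one equivalent of ylide at −78 °C lets the aldehyde outrun the ketone and the enone β-carbon.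

Step 9
Reactants: 20 hex-5-ynoic acid
Product: 22 7-hydroxyhept-5-ynoic acid, via dilithio hexynoate 21 (not isolated)
Conditions: n-BuLi (2.1 equiv), THF, −78 to 0 °C; (CH2O)n, 0 to 20 °C; aq. HCl
Reagents that add atoms: paraformaldehyde (as formaldehyde), C=O
Why: Alkynylation of an aldehyde: the carboxylate acetylide dianion reacts with formaldehyde at its more nucleophilic acetylide carbon.

Step 10
Reactants: 22 7-hydroxyhept-5-ynoic acid
Product: 23 methyl 7-hydroxyhept-5-ynoate
Conditions: MeOH, cat. H2SO4, 20 °C
Reagents that add atoms: methanol, CO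
Why: Fischer esterification, to which the propargylic alcohol is inert.

Step 11
Reactants: 23 methyl 7-hydroxyhept-5-ynoate
Product: 24 methyl (Z)-7-hydroxyhept-5-enoate
Conditions: H2 (1 atm), Pd/CaCO3 poisoned with Pb(OAc)2, quinoline, EtOAc, 20 °C
Reagents that add atoms: none
Why: Lindlar-type semihydrogenation delivers both hydrogens to one face of the alkyne and stops at the Z-alkene C5=C6.

Step 12
Reactants: 24 methyl (Z)-7-hydroxyhept-5-enoate
Product: 25 methyl (Z)-7-oxohept-5-enoate
Conditions: MnO2, CH2Cl2, 20 °C, short reaction time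
Reagents that add atoms: none
Why: MnO2 oxidises the allylic alcohol under neutral heterogeneous conditions, which keeps the Z geometry of the enal.

Step 13
Reactants: 19 (S)-2-bromo-4-[(Z)-oct-2-en-1-yl]-4-(triethylsilyloxy)cyclopent-2-en-1-one; 25 methyl (Z)-7-oxohept-5-enoate
Product: 27 methyl (5Z,7S)-7-[(1R,2S)-4-bromo-2-[(Z)-oct-2-en-1-yl]-5-oxo-2-(triethylsilyloxy)cyclopent-3-en-1-yl]-7-hydroxyhept-5-enoate, via lithium dienolate 26 (not isolated)
Conditions: 19, LiN(i-Pr)2 (1.05 equiv), THF, −78 °C; 25, −78 °C, short contact; AcOH, −78 °C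
Reagents that add atoms: none
Why: Aldol addition through a Zimmerman–Traxler chair: the ring-locked E-enolate gives the anti pair (8R,7S), and the aldehyde approaches C8 on the face opposite the C12 octenyl chain (syn to the smaller C–O bond), which is also the thermodynamically preferred trans arrangement of the two carbon chains.

Step 14
Reactants: 27 methyl (5Z,7S)-7-[(1R,2S)-4-bromo-2-[(Z)-oct-2-en-1-yl]-5-oxo-2-(triethylsilyloxy)cyclopent-3-en-1-yl]-7-hydroxyhept-5-enoate
Product: 29 methyl (5Z,7S)-7-acetoxy-7-[(1R,2S)-4-bromo-2-hydroxy-2-[(Z)-oct-2-en-1-yl]-5-oxocyclopent-3-en-1-yl]hept-5-enoate (target), via silyl ether acetate 28 (not isolated)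
Conditions: Ac2O, pyridine, 0 °C; then HF·pyridine, THF, 0 °C
Reagents that add atoms: acetic anhydride, CC(=O)OC(C)=O
Why: Acetylation of the only free hydroxyl (C7) at low temperature without a stronger base avoids E1cB loss of acetate, and fluoride then cleaves the tertiary silyl ether under weakly acidic conditions that leave C8, the acetate and the methyl ester untouched.

Compound list
1 | tert-butyldimethyl(prop-2-yn-1-yloxy)silane | C#CCO[Si](C)(C)C(C)(C)C | starting material
2 | C,O-dilithio derivative of 1-(tert-butyldimethylsilyl)prop-2-yn-1-ol (formed in the flask) | [Li+].[Li+].[C-]#CC([O-])[Si](C)(C)C(C)(C)C | intermediate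
3 | 1-(tert-butyldimethylsilyl)prop-2-yn-1-ol (racemic) | C#CC(O)[Si](C)(C)C(C)(C)C | intermediate
4 | menthyl 4-methylbenzenesulfinate (one enantiomer of the crystalline diastereomer, drawn without its configuration, as is the sulfinyl group in 6–8 and 11–14) | CC1CCC(C(C1)OS(=O)c1ccc(C)cc1)C(C)C | starting material
5 | bis(bromomagnesium) derivative of 3 (formed in the flask) | Br[Mg]C#CC(O[Mg]Br)[Si](C)(C)C(C)(C)C | intermediate
6 | 1-(tert-butyldimethylsilyl)-3-(4-methylphenylsulfinyl)prop-2-yn-1-ol (both carbinol epimers) | Cc1ccc(cc1)S(=O)C#CC(O)[Si](C)(C)C(C)(C)C | intermediate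
7 | (E)-1-(tert-butyldimethylsilyl)-3-(4-methylphenylsulfinyl)prop-2-en-1-ol (both carbinol epimers) | Cc1ccc(cc1)S(=O)/C=C/C(O)[Si](C)(C)C(C)(C)C | intermediate
8 | (E)-1-(tert-butyldimethylsilyl)-3-(4-methylphenylsulfinyl)prop-2-en-1-one | Cc1ccc(cc1)S(=O)/C=C/C(=O)[Si](C)(C)C(C)(C)C | intermediate
9 | 4,4-dimethoxybutan-2-one | COC(OC)CC(C)=O | starting material
10 | lithium enolate of 9, methyl side (formed in the flask) | [Li+].C=C([O-])CC(OC)OC | intermediate
11 | lithium α-silyl alkoxide from 1,2-addition of 10 to 8 (formed in the flask) | [Li+].COC(OC)CC(=O)CC([O-])(/C=C/S(=O)c1ccc(C)cc1)[Si](C)(C)C(C)(C)C | intermediate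
12 | sulfinyl-stabilised siloxyallyl lithium after the Brook shift (formed in the flask) | [Li+].COC(OC)CC(=O)CC(O[Si](C)(C)C(C)(C)C)=C[CH-]S(=O)c1ccc(C)cc1 | intermediate
13 | (1R,2R)-4-(tert-butyldimethylsilyloxy)-1-(2,2-dimethoxyethyl)-2-(4-methylphenylsulfinyl)cyclopent-3-en-1-ol | COC(OC)C[C@@]1(O)[C@H](S(=O)c2ccc(C)cc2)C=C(O[Si](C)(C)C(C)(C)C)C1 | intermediate
14 | 2-bromo-4-(2,2-dimethoxyethyl)-4-hydroxy-3-(4-methylphenylsulfinyl)cyclopentan-1-one, Br trans to S, S cis to OH (formed in the flask) | COC(OC)C[C@@]1(O)[C@H](S(=O)c2ccc(C)cc2)[C@@H](Br)C(=O)C1 | intermediate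
15 | (S)-2-bromo-4-(2,2-dimethoxyethyl)-4-hydroxycyclopent-2-en-1-one | COC(OC)C[C@@]1(O)C=C(Br)C(=O)C1 | intermediate
16 | (S)-2-[3-bromo-4-oxo-1-(triethylsilyloxy)cyclopent-2-en-1-yl]acetaldehyde | O=CC[C@@]1(O[Si](CC)(CC)CC)C=C(Br)C(=O)C1 | intermediate
17 | hexyltriphenylphosphonium bromide | CCCCCC[P+](c1ccccc1)(c1ccccc1)c1ccccc1.[Br-] | starting material
18 | hexylidenetriphenylphosphorane (formed in the flask) | CCCCCC=P(c1ccccc1)(c1ccccc1)c1ccccc1 | intermediate
19 | (S)-2-bromo-4-[(Z)-oct-2-en-1-yl]-4-(triethylsilyloxy)cyclopent-2-en-1-one | CCCCC/C=C\C[C@@]1(O[Si](CC)(CC)CC)C=C(Br)C(=O)C1 | intermediate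
20 | hex-5-ynoic acid | C#CCCCC(=O)O | starting material
21 | dilithium salt of hex-5-ynoic acid, carboxylate and acetylide (formed in the flask) | [Li+].[Li+].[C-]#CCCCC(=O)[O-] | intermediate
22 | 7-hydroxyhept-5-ynoic acid | OCC#CCCCC(=O)O | intermediate
23 | methyl 7-hydroxyhept-5-ynoate | OCC#CCCCC(=O)OC | intermediate
24 | methyl (Z)-7-hydroxyhept-5-enoate | OC/C=C\CCCC(=O)OC | intermediate
25 | methyl (Z)-7-oxohept-5-enoate | O=C/C=C\CCCC(=O)OC | intermediate
26 | lithium cross-conjugated dienolate of 19 (formed in the flask) | [Li+].CCCCC/C=C\C[C@@]1(O[Si](CC)(CC)CC)C=C(Br)C([O-])=C1 | intermediate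
27 | methyl (5Z,7S)-7-[(1R,2S)-4-bromo-2-[(Z)-oct-2-en-1-yl]-5-oxo-2-(triethylsilyloxy)cyclopent-3-en-1-yl]-7-hydroxyhept-5-enoate | CCCCC/C=C\C[C@@]1(O[Si](CC)(CC)CC)C=C(Br)C(=O)[C@@H]1[C@H](/C=C\CCCC(=O)OC)O | intermediate
28 | methyl (5Z,7S)-7-acetoxy-7-[(1R,2S)-4-bromo-2-[(Z)-oct-2-en-1-yl]-5-oxo-2-(triethylsilyloxy)cyclopent-3-en-1-yl]hept-5-enoate (formed in the flask) | CCCCC/C=C\C[C@@]1(O[Si](CC)(CC)CC)C=C(Br)C(=O)[C@@H]1[C@H](/C=C\CCCC(=O)OC)OC(C)=O | intermediate
29 | methyl (5Z,7S)-7-acetoxy-7-[(1R,2S)-4-bromo-2-hydroxy-2-[(Z)-oct-2-en-1-yl]-5-oxocyclopent-3-en-1-yl]hept-5-enoate | CCCCC/C=C\C[C@@]1(O)C=C(Br)C(=O)[C@@H]1[C@H](/C=C\CCCC(=O)OC)OC(C)=O | target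

Total step count: 14. Longest linear sequence: 10 (steps 1 to 8, 13 and 14).

Steps most likely to fail

Risk 1 (step 5, the labelled step).
- **What may go wrong:** The enolate may add in conjugate fashion at C11 with loss of sulfenate. The sulfur chirality may be transmitted poorly to C11 and C12 (poor facial selectivity), which would surface as eroded enantiopurity because the auxiliary is lost in step 6. The allylic sulfoxide may also undergo an early [2,3]-shift before bromination.
- **Fallback:** It uses known chemistry, sets out from 3 and 9, and comes back at 15. Compound 3 is oxidised with MnO2 to 1-(tert-butyldimethylsilyl)prop-2-yn-1-one F1. Thiophenol with catalytic Et3N adds to give (E)-1-(tert-butyldimethylsilyl)-3-(phenylthio)prop-2-en-1-one F2. F2 and enolate 10 undergo the established phenylthio version of the annulation to racemic 4-(tert-butyldimethylsilyloxy)-1-(2,2-dimethoxyethyl)-2-(phenylthio)cyclopent-3-en-1-ol F3. N-Bromosuccinimide, then m-CPBA at −78 °C and warming, give racemic 2-bromo-4-(2,2-dimethoxyethyl)-4-hydroxycyclopent-2-en-1-one F4. Its enantiomers are separated by preparative chromatography on a cellulose carbamate phase to deliver 15.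

Risk 2 (step 8).
- **What may go wrong:** The ylide may attack the bromoenone (conjugate addition or olefination of the ketone). The basic ylide may also induce β-elimination of the silyloxy group from the enolisable aldehyde.
- **Fallback:** It sets out from 13 and comes back at 19. The olefination is moved ahead of the bromination.
 - Bu4NF buffered with AcOH desilylates 13 and expels sulfenate to give (S)-4-(2,2-dimethoxyethyl)-4-hydroxycyclopent-2-en-1-one F5.
 - Et3SiOTf with 2,6-lutidine, then water, gives (S)-2-[4-oxo-1-(triethylsilyloxy)cyclopent-2-en-1-yl]acetaldehyde F6.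
 - Ylide 18 converts this less electrophilic enone aldehyde into (S)-4-[(Z)-oct-2-en-1-yl]-4-(triethylsilyloxy)cyclopent-2-en-1-one F7.
 - Nucleophilic epoxidation (t-BuOOH, DBU) touches only the enone and gives (4S)-2,3-epoxy-4-[(Z)-oct-2-en-1-yl]-4-(triethylsilyloxy)cyclopentan-1-one F8.
 - Bromide opening at C10 with dehydration (NaBr, Amberlyst 15, acetone) leads to 19 without exposing the Z-alkene to an electrophilic bromine source.

Risk 3 (step 13).
- **What may go wrong:** Facial selectivity at C8 next to the fully substituted C12 may be poor. The anti/syn selectivity at C7 with a lithium enolate may be low. The enal may isomerise from Z to E under basic conditions, and the aldolate may undergo retro-aldol equilibration.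
- **Fallback:** It sets out from 19 and comes back at 27. Soft enolisation with (c-C6H11)2BCl and Et3N in Et2O at −78 °C gives the dicyclohexylboron dienolate of 19 F9. This adds to 25 through a tighter boron-centred chair without any free amide base. Work-up with MeOH and pH 7 buffer releases 27.

Further compounds
F1 | step 5 | 1-(tert-butyldimethylsilyl)prop-2-yn-1-one | C#CC(=O)[Si](C)(C)C(C)(C)C
F2 | step 5 | (E)-1-(tert-butyldimethylsilyl)-3-(phenylthio)prop-2-en-1-one | CC(C)(C)[Si](C)(C)C(=O)/C=C/Sc1ccccc1
F3 | step 5 | racemic 4-(tert-butyldimethylsilyloxy)-1-(2,2-dimethoxyethyl)-2-(phenylthio)cyclopent-3-en-1-ol | COC(OC)CC1(O)C(Sc2ccccc2)C=C(O[Si](C)(C)C(C)(C)C)C1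
F4 | step 5 | racemic 2-bromo-4-(2,2-dimethoxyethyl)-4-hydroxycyclopent-2-en-1-one | COC(OC)CC1(O)C=C(Br)C(=O)C1
F5 | step 8 | (S)-4-(2,2-dimethoxyethyl)-4-hydroxycyclopent-2-en-1-one | COC(OC)C[C@@]1(O)C=CC(=O)C1
F6 | step 8 | (S)-2-[4-oxo-1-(triethylsilyloxy)cyclopent-2-en-1-yl]acetaldehyde | O=CC[C@@]1(O[Si](CC)(CC)CC)C=CC(=O)C1
F7 | step 8 | (S)-4-[(Z)-oct-2-en-1-yl]-4-(triethylsilyloxy)cyclopent-2-en-1-one | CCCCC/C=C\C[C@@]1(O[Si](CC)(CC)CC)C=CC(=O)C1
F8 | step 8 | (4S)-2,3-epoxy-4-[(Z)-oct-2-en-1-yl]-4-(triethylsilyloxy)cyclopentan-1-one (epoxide face open, both centres are lost again) | CCCCC/C=C\C[C@@]1(O[Si](CC)(CC)CC)C2OC2C(=O)C1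
F9 | step 13 | dicyclohexylboron dienolate of 19 | CCCCC/C=C\C[C@@]1(O[Si](CC)(CC)CC)C=C(Br)C(OB(C2CCCCC2)C2CCCCC2)=C1
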